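## Retrosynthetic overview

1. 26 ⇒ aldehyde 22 + 2-hydroxy-5-methoxy-1,4-benzoquinone 24; the C15–quinone bond is made last by organocatalytic reductive alkylation.
2. Decalin 18 ⇒ ten-membered epoxy-allylsilane 17. Rings A (C1–C5, C10) and B (C5–C10) share only the C5–C10 bond, so C1…C10 form one cyclodecane perimeter; joining C5 to C10 across it (C10 = epoxide carbon, C4=C5 = allylsilane) makes both rings and the C4 methylene at once.
3. 17 ⇒ α-hydroxy ketone 14 + CH3MgBr; the C10 methyl is brought in last, then the C1 oxygen is closed onto C10 as the epoxide with inversion at C1.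
4. 14 ⇒ trans-1,2-dialkenylcyclohexanol 12 (anionic oxy-Cope ring expansion, enolate hydroxylation); 12 ⇒ cyclohexene oxide 7 + the Grignard reagent of 8, then oxidation and vinyl addition.
5. 7 ⇒ 2-methylcyclohex-2-enone 1 (asymmetric methyl conjugate addition/formaldehyde aldol sets C8 and C9). Ring order: cyclohexane ring (from 1) → ten-membered ring (step 9) → rings A and B together (step 12).

Key step: step 12

Remark: target numbering is kept for all intermediates (C1–C10 ring carbons, C15 the CH2 on C9; β is the face of the C10 methyl, α the other face); the C4=C5 bond of the ten-membered compounds has C3 and C6 trans across it, which is (Z) by the CIP rules because CH2SiMe3 outranks C3; the phosphoramidite enantiomer in step 1 is assumed to be the one that gives the 8S adduct.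

## Route

Step 1
Reactants: 1 2-methylcyclohex-2-en-1-one
Product: 3 (2S,3S)-2-(hydroxymethyl)-2,3-dimethylcyclohexan-1-one, via dimethylaluminium enolate 2 (not isolated)
Conditions: Me3Al, copper thiophene-2-carboxylate (CuTC, 2 mol %), BINOL-derived phosphoramidite ligand (4 mol %), Et2O, −30 °C; then monomeric CH2O in THF, −78 → −20 °C; aq. NH4Cl
Reagents that add atoms: trimethylaluminium C[Al](C)C; formaldehyde C=O
Why: Copper-catalysed asymmetric conjugate addition of Me3Al to the 2-substituted enone sets C8 under ligand control, and the tetrasubstituted aluminium enolate is trapped by an aldol addition to formaldehyde on the face anti to the new C8 methyl, which sets the quaternary C9 with CH2OH trans to that methyl.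

Step 2
Reactants: 3 (2S,3S)-2-(hydroxymethyl)-2,3-dimethylcyclohexan-1-one
Product: 4 (2S,3S)-2-{[tert-butyl(diphenyl)silyl]oxymethyl}-2,3-dimethylcyclohexan-1-one
Conditions: t-BuPh2SiCl, imidazole, DMF, rt
Reagents that add atoms: tert-butyl(chloro)diphenylsilane CC(C)(C)[Si](Cl)(c1ccccc1)c1ccccc1
Why: Imidazole-mediated silylation of the primary alcohol stops retro-aldol loss of formaldehyde and installs a bulky, non-coordinating ether that lasts until step 15.

Step 3
Reactants: 4 (2S,3S)-2-{[tert-butyl(diphenyl)silyl]oxymethyl}-2,3-dimethylcyclohexan-1-one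
Product: 5 (5S,6S)-6-{[tert-butyl(diphenyl)silyl]oxymethyl}-5,6-dimethylcyclohex-1-en-1-yl trifluoromethanesulfonate
Conditions: KN(SiMe3)2, THF, −78 °C; PhNTf2, −78 → 0 °C; aq. NH4Cl
Reagents that add atoms: N-phenylbis(trifluoromethanesulfonimide) O=S(=O)(N(c1ccccc1)S(=O)(=O)C(F)(F)F)C(F)(F)F
Why: Because C9 is quaternary the ketone can enolise only towards C5, so enolate O-sulfonylation gives a single enol triflate.

Step 4
Reactants: 5 (5S,6S)-6-{[tert-butyl(diphenyl)silyl]oxymethyl}-5,6-dimethylcyclohex-1-en-1-yl trifluoromethanesulfonate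
Product: 6 (3R,4S)-3-{[tert-butyl(diphenyl)silyl]oxymethyl}-3,4-dimethylcyclohex-1-ene
Conditions: Pd(OAc)2 (5 mol %), PPh3, Bu3N, HCO2H, DMF, 60 °C
Reagents that add atoms: none
Why: Palladium-catalysed formate reduction of the alkenyl triflate (Pd(OAc)2, divalent palladium, is reduced in the flask to the zerovalent palladium catalyst) replaces OTf by H and leaves the C5=C10 double bond in place.

Step 5
Reactants: 6 (3R,4S)-3-{[tert-butyl(diphenyl)silyl]oxymethyl}-3,4-dimethylcyclohex-1-ene
Product: 7 C5–C10 α-epoxide of 6 (oxirane oxygen cis to CH2OSi and trans to both methyls)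
Conditions: mCPBA, CH2Cl2, 0 °C
Reagents that add atoms: 3-chloroperoxybenzoic acid O=C(OO)c1cccc(Cl)c1
Why: Prilezhaev epoxidation should take the α face, anti to the pseudo-axial C9 methyl of the half-chair that keeps the C8 methyl equatorial (the other half-chair is screened on both faces), so both new centres carry oxygen cis to CH2OSi.

Step 6
Reactants: 7 C5–C10 α-epoxide; 8 2-bromo-3-(trimethylsilyl)prop-1-ene
Product: 10 trans-alcohol with C10 OH α and C5 [3-(trimethylsilyl)prop-1-en-2-yl] β, via alkenyl Grignard reagent 9 (not isolated)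
Conditions: 8, Mg, THF, rt; CuI (10 mol %), then 7, THF, −20 °C → rt; aq. NH4Cl
Reagents that add atoms: none
Why: Copper-catalysed SN2 opening of the epoxide by the alkenyl Grignard reagent, a known use of this reagent, should occur at C5 because C10 is neopentyl, in the trans-diaxial (Fürst–Plattner) mode, so C5 is set by inversion with the alkenyl group β (cis to both methyls) and the C10 hydroxyl α.

Step 7
Reactants: 10 trans-alcohol with C10 OH α and C5 alkenyl β
Product: 11 cyclohexanone (C10=O) with the C5 [3-(trimethylsilyl)prop-1-en-2-yl] group β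
Conditions: Dess–Martin periodinane, pyridine, CH2Cl2, 0 °C
Reagents that add atoms: none
Why: Buffered Dess–Martin oxidation gives the β,γ-unsaturated ketone without acid or base, so the C5 centre, the position of the double bond and the allylsilane are not touched.

Step 8
Reactants: 11 cyclohexanone with the C5 alkenyl group β
Product: 12 tertiary carbinol with C10 vinyl α and OH β and C5 alkenyl β (the two alkenyl groups trans)
Conditions: CH2=CHMgBr, CeCl3 (anhydrous), THF, −78 → 0 °C; aq. NH4Cl
Reagents that add atoms: vinylmagnesium bromide C=C[Mg]Br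
Why: Organocerium 1,2-addition avoids enolisation towards C5, and since the β face of C10 is screened in either chair (by the axial C8 methyl, or by the axial C9 methyl and C5 alkenyl group) the vinyl group should enter from the α face, trans to the C5 alkenyl group, which sets C10.

Step 9
Reactants: 12 tertiary carbinol with C10 vinyl α and OH β and C5 alkenyl β
Product: 14 (1S,4Z,8S,9S)-1-hydroxy ten-membered ketone (C10=O; C4 bears CH2SiMe3; C9 bears CH3 and CH2OSi), via ten-membered potassium enolate 13 (not isolated)
Conditions: KN(SiMe3)2, 18-crown-6, THF, 0 °C → rt; then −78 °C, 3-phenyl-2-(phenylsulfonyl)oxaziridine; aq. NH4Cl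
Reagents that add atoms: 3-phenyl-2-(phenylsulfonyl)oxaziridine O=S(=O)(c1ccccc1)N1OC1c1ccccc1
Why: The potassium alkoxide undergoes the anionic oxy-Cope [3,3] rearrangement through the chair transition state with both alkenyl groups equatorial, so both new double bonds (C1=C10 enolate and C4=C5) are trans within the ring, and the enolate is then hydroxylated (Davis oxidation) at C1 from the outer face of its preferred conformer (C8 methyl outward, enolate oxygen α), which should set C1 as S.

Step 10
Reactants: 14 (1S,4Z,8S,9S)-1-hydroxy ten-membered ketone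
Product: 15 (1S,4Z,8S,9S,10R)-1,10-diol with the new CH3 on C10
Conditions: CH3MgBr (3 equiv), THF, −78 → 0 °C; aq. NH4Cl
Reagents that add atoms: methylmagnesium bromide C[Mg]Br
Why: Chelation-controlled Grignard addition (Cram chelate through the C1 magnesium alkoxide) should deliver methyl to the C10 ketone from the ring periphery, on the side of H1 and away from C8, which sets C10 as R; the methyl group, arriving last, takes the outer position that an epoxidising reagent acting on the C1=C10 olefin would have taken, and the oxygen ends on the face that the transannular closure needs.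

Step 11
Reactants: 15 (1S,4Z,8S,9S,10R)-1,10-diol
Product: 17 (1R,4Z,8S,9S,10R)-1,10-epoxide (trans epoxide; C4 CH2SiMe3; C8 CH3; C9 CH3 and CH2OSiPh2t-Bu; C10 CH3), via C1 mesylate 16 (not isolated)
Conditions: MsCl, Et3N, CH2Cl2, −20 °C; then K2CO3, MeOH, rt; filtration through Et3N-deactivated silica
Reagents that add atoms: none
Why: The secondary C1 hydroxyl is sulfonylated in preference to the tertiary one and the C10 alkoxide then displaces the mesylate in an intramolecular Williamson (SN2) closure with inversion at C1, which gives the trans epoxide with C1 R and C10 R.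

Step 12
Reactants: 17 (1R,4Z,8S,9S,10R)-1,10-epoxide
Product: 18 (1R,5S,8S,9R,10S)-decalin with 4-methylene, C1 β-OH, 5α-H, 8β-CH3, 9β-CH3, 9α-CH2OSiPh2t-Bu and 10β-CH3
Conditions: Et2AlCl (1.5 equiv), CH2Cl2, −78 → −40 °C; aq. NaHCO3
Reagents that add atoms: none
Why: Et2AlCl binds the epoxide oxygen, and the C10–O bond ionises at the tertiary carbon as the C4=C5 π bond, held across the ring within bonding distance, attacks C10 from the inside face (anti to the leaving oxygen, inversion at C10); the β-silyl cation at C4 then loses Me3Si to chloride and gives the exocyclic methylene regiospecifically (anti SE2′). The closest known reactions are the Lewis-acid transannular cyclisation of 1,10-epoxygermacra-4-enes to eudesmanes and epoxide-initiated, allylsilane-terminated cation–olefin cyclisations. The single C5–C10 bond divides the ten-membered ring into ring A (C1–C5, C10; 6-endo with respect to both epoxide and olefin) and ring B (C5–C10; 6-exo with respect to both). C10 is fixed by the 10R epoxide through inversion, C1 keeps its configuration and becomes the equatorial β-carbinol, and C5 is set by the chair–chair folding in which the in-ring trans C4=C5 bond lies crossed over the epoxide with CH2SiMe3 on the β face, so that H5 ends α and the fusion trans. The step needs opening at C10 and not C1 (secured by the tertiary centre and the nucleophilic allylsilane), the exocyclic olefin (secured by silicon), and trans fusion over the array with ring A as a boat that would give the cis-fused isomer (favoured by the usual chair–chair preference and by the bulky CH2OSi group, which is axial and remote from the aluminium-bound oxygen only in the chair–chair array). The chair–chair array carries the C8 methyl axial and syn to the C10 methyl, so its margin is smaller than in the germacrene cases, and this is where the risk of the route is placed.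

Step 13
Reactants: 18 decalin C1 β-alcohol
Product: 19 O-(C1) S-methyl xanthate of 18
Conditions: NaH, imidazole (cat.), THF, 0 °C; CS2; MeI, rt
Reagents that add atoms: carbon disulfide S=C=S; iodomethane CI
Why: Xanthate formation on the equatorial C1 alkoxide is the first half of the Barton–McCombie deoxygenation and tolerates the silyl ether and the methylene group.

Step 14
Reactants: 19 O-(C1) S-methyl xanthate
Product: 20 (5S,8S,9R,10S)-decalin silyl ether with C1 as CH2
Conditions: Bu3SnH, AIBN (cat.), toluene, 110 °C
Reagents that add atoms: none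
Why: Barton–McCombie radical deoxygenation, in which the secondary C1 radical formed by β-scission takes hydrogen from Bu3SnH and has only 5-endo paths to the C4 methylene, so it is reduced and not cyclised.

Step 15
Reactants: 20 1-deoxy decalin silyl ether
Product: 21 decalin C15 primary alcohol (9α-CH2OH)
Conditions: Bu4NF, THF, 50 °C; aq. NH4Cl
Reagents that add atoms: none
Why: Fluoride cleavage of the silyl ether frees the neopentyl alcohol without touching the exocyclic olefin.

Step 16
Reactants: 21 decalin C15 primary alcohol
Product: 22 decalin C15 aldehyde (9α-CHO)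
Conditions: Dess–Martin periodinane, pyridine, CH2Cl2, rt
Reagents that add atoms: none
Why: Dess–Martin oxidation gives an aldehyde that has no α hydrogen and therefore cannot epimerise or enolise.

Step 17
Reactants: 23 2,5-dimethoxy-1,4-benzoquinone
Product: 24 2-hydroxy-5-methoxy-1,4-benzoquinone
Conditions: NaOH (1.05 equiv), H2O/THF, 0 °C → rt; then 1 M HCl
Reagents that add atoms: sodium hydroxide [Na+].[OH-]
Why: Vinylogous ester hydrolysis by addition–elimination of hydroxide should stop after one exchange because the product is a vinylogous carboxylate anion that resists a second attack.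

Step 18
Reactants: 22 decalin C15 aldehyde; 24 2-hydroxy-5-methoxy-1,4-benzoquinone
Product: 26 target (5S,8S,9R,10S)-2-hydroxy-5-methoxy-3-(decalinylmethyl)-1,4-benzoquinone, via alkylidene trione 25 (not isolated)
Conditions: L-proline (20 mol %), diethyl 2,6-dimethyl-1,4-dihydropyridine-3,5-dicarboxylate (1.2 equiv), CH2Cl2, rt → 40 °C
Reagents that add atoms: none
Why: Proline-catalysed Knoevenagel condensation of the hydroxyquinone (at the carbon between C–OH and C=O) with the aldehyde gives the alkylidene trione, which is reduced in the flask by hydride transfer from the Hantzsch ester (three-component reductive alkylation), so the side chain arrives next to the hydroxyl and no stereocentre is formed.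

## Compound list

1 | 2-methylcyclohex-2-en-1-one | CC1=CCCCC1=O | starting material
2 | dimethylaluminium enolate of (3S)-2,3-dimethylcyclohexanone | C[Al](C)OC1=C(C)[C@@H](C)CCC1 | intermediate (not isolated)
3 | (2S,3S)-2-(hydroxymethyl)-2,3-dimethylcyclohexan-1-one | O=C1CCC[C@H](C)[C@@]1(C)CO | intermediate
4 | (2S,3S)-2-{[tert-butyl(diphenyl)silyl]oxymethyl}-2,3-dimethylcyclohexan-1-one | O=C1CCC[C@H](C)[C@@]1(C)CO[Si](c2ccccc2)(c2ccccc2)C(C)(C)C | intermediate
5 | (5S,6S)-6-{[tert-butyl(diphenyl)silyl]oxymethyl}-5,6-dimethylcyclohex-1-en-1-yl trifluoromethanesulfonate | O=S(=O)(OC1=CCC[C@H](C)[C@@]1(C)CO[Si](c2ccccc2)(c2ccccc2)C(C)(C)C)C(F)(F)F | intermediate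
6 | (3R,4S)-3-{[tert-butyl(diphenyl)silyl]oxymethyl}-3,4-dimethylcyclohex-1-ene | C1=CCC[C@H](C)[C@@]1(C)CO[Si](c2ccccc2)(c2ccccc2)C(C)(C)C | intermediate
7 | C5–C10 α-epoxide of 6 (oxygen cis to CH2OSi, trans to both methyls) | O1[C@H]2[C@@H]1CC[C@H](C)[C@@]2(C)CO[Si](c3ccccc3)(c3ccccc3)C(C)(C)C | intermediate
8 | 2-bromo-3-(trimethylsilyl)prop-1-ene | C[Si](C)(C)CC(Br)=C | starting material
9 | [3-(trimethylsilyl)prop-1-en-2-yl]magnesium bromide | C[Si](C)(C)CC(=C)[Mg]Br | intermediate (not isolated)
10 | cyclohexanol with C10 OH α, C5 [3-(trimethylsilyl)prop-1-en-2-yl] β, C8 CH3 β, C9 CH3 β and CH2OSiPh2t-Bu α | O[C@H]1[C@H](C(=C)C[Si](C)(C)C)CC[C@H](C)[C@@]1(C)CO[Si](c2ccccc2)(c2ccccc2)C(C)(C)C | intermediate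
11 | cyclohexanone (C10=O) with C5 [3-(trimethylsilyl)prop-1-en-2-yl] β | O=C1[C@H](C(=C)C[Si](C)(C)C)CC[C@H](C)[C@@]1(C)CO[Si](c2ccccc2)(c2ccccc2)C(C)(C)C | intermediate
12 | tertiary carbinol with C10 vinyl α and OH β, C5 alkenyl β | C=C[C@@]1(O)[C@H](C(=C)C[Si](C)(C)C)CC[C@H](C)[C@@]1(C)CO[Si](c2ccccc2)(c2ccccc2)C(C)(C)C | intermediate
13 | potassium (1Z,4Z)-enolate of the ten-membered ketone (both ring double bonds trans within the ring) | [K+].[O-]/C1=C\CC/C(C[Si](C)(C)C)=C/CC[C@H](C)[C@@]1(C)CO[Si](c2ccccc2)(c2ccccc2)C(C)(C)C | intermediate (not isolated)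
14 | (1S,4Z,8S,9S)-1-hydroxy ten-membered ketone (C10=O) | O=C1[C@@H](O)CC/C(C[Si](C)(C)C)=C/CC[C@H](C)[C@@]1(C)CO[Si](c2ccccc2)(c2ccccc2)C(C)(C)C | intermediate
15 | (1S,4Z,8S,9S,10R)-10-methyl-1,10-diol | C[C@]1(O)[C@@H](O)CC/C(C[Si](C)(C)C)=C/CC[C@H](C)[C@@]1(C)CO[Si](c2ccccc2)(c2ccccc2)C(C)(C)C | intermediate
16 | C1 methanesulfonate of 15 | C[C@]1(O)[C@@H](OS(C)(=O)=O)CC/C(C[Si](C)(C)C)=C/CC[C@H](C)[C@@]1(C)CO[Si](c2ccccc2)(c2ccccc2)C(C)(C)C | intermediate (not isolated)
17 | (1R,4Z,8S,9S,10R)-1,10-epoxy ten-membered allylsilane | C[C@]12O[C@@H]1CC/C(C[Si](C)(C)C)=C/CC[C@H](C)[C@@]2(C)CO[Si](c3ccccc3)(c3ccccc3)C(C)(C)C | intermediate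
18 | (1R,5S,8S,9R,10S)-4-methylene decalin, C1 β-OH, C15 OSiPh2t-Bu | C=C1CC[C@@H](O)[C@@]2(C)[C@H]1CC[C@H](C)[C@@]2(C)CO[Si](c3ccccc3)(c3ccccc3)C(C)(C)C | intermediate
19 | O-(C1) S-methyl xanthate of 18 | C=C1CC[C@@H](OC(=S)SC)[C@@]2(C)[C@H]1CC[C@H](C)[C@@]2(C)CO[Si](c3ccccc3)(c3ccccc3)C(C)(C)C | intermediate
20 | (5S,8S,9R,10S)-1-deoxy decalin C15 silyl ether | C=C1CCC[C@@]2(C)[C@H]1CC[C@H](C)[C@@]2(C)CO[Si](c3ccccc3)(c3ccccc3)C(C)(C)C | intermediate
21 | (5S,8S,9R,10S)-decalin C15 alcohol | C=C1CCC[C@@]2(C)[C@H]1CC[C@H](C)[C@@]2(C)CO | intermediate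
22 | (5S,8S,9R,10S)-decalin C15 aldehyde | C=C1CCC[C@@]2(C)[C@H]1CC[C@H](C)[C@@]2(C)C=O | intermediate
23 | 2,5-dimethoxy-1,4-benzoquinone | COC1=CC(=O)C(OC)=CC1=O | starting material
24 | 2-hydroxy-5-methoxy-1,4-benzoquinone | COC1=CC(=O)C(O)=CC1=O | intermediate
25 | alkylidene trione from 22 and 24 (geometry of the new C=C not defined) | C=C1CCC[C@@]2(C)[C@H]1CC[C@H](C)[C@@]2(C)C=C1C(=O)C(=O)C=C(OC)C1=O | intermediate (not isolated)
26 | target CNP0109104.1, (5S,8S,9R,10S) | C=C1CCC[C@@]2(C)[C@H]1CC[C@H](C)[C@@]2(C)CC1=C(O)C(=O)C=C(OC)C1=O | target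

## Step count and risks

Total steps: 18. Longest linear sequence: 17 (steps 1–16 and 18).

**Step 12.** What may go wrong: closure through the competing array with ring A as a boat, which keeps the C8 methyl equatorial and would give cis fusion; a 1,2-hydride shift of the Lewis-acid-opened epoxide to a ring ketone before the C–C bond forms; protodesilylation of the allylsilane. Fallback, setting out from 17 and returning at 18: replace the cationic opening by the homolytic one with Cp2TiCl (trivalent titanium, made in THF from Cp2TiCl2 and Mn dust), the radical transannular cyclisation known for 1,10-epoxygermacrenes. The tertiary C10 radical should add to C5 and the C4 radical end by loss of a neighbouring hydrogen, giving the exocyclic (E)-alkenylsilane decalin F1 together with its ring-olefin isomer, the Δ3 allylsilane decalin F2. Short treatment of the mixture with CF3CO2H (CH2Cl2, −20 °C) should protodesilylate both (at the silicon-bearing carbon of F1, in the SE2′ sense for F2) to 18.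

**Step 9.** What may go wrong: transfer of the Me3Si group from carbon to the crown-ether-activated alkoxide oxygen through a six-membered transition state before the rearrangement; hydroxylation of the minor enolate conformer, giving the wrong C1 epimer and later the cis epoxide; addition of the enolate to the sulfonimine by-product. Fallback, setting out from 12 and returning at 14: run the [3,3] shift thermally on the free alcohol without base (diglyme, about 200 °C, base-washed sealed tube; the thermal oxy-Cope of 1,2-divinylcyclohexanols). After enol–ketone tautomerisation this should give the ten-membered ketone F3. F3 can enolise only towards C1, so KN(SiMe3)2 (THF, −78 °C) followed by the Davis oxaziridine should give 14 from an equilibrated enolate.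

**Step 18.** What may go wrong: no condensation at the aldehyde carbon, which is flanked by two quaternary carbons; reduction of the quinone by the dihydropyridine faster than condensation. Fallback, setting out from 22 and returning at 26: add 2,3,5,6-tetramethoxyphenyllithium (1,2,4,5-tetramethoxybenzene, n-BuLi, THF, 0 °C; then 22, −78 → 0 °C) to give the benzylic alcohol F4 as a C15 epimer mixture. NaH, CS2 and MeI give the xanthate F5, and Bu3SnH/AIBN the tetramethoxyarene F6 (Barton–McCombie). (NH4)2Ce(NO3)6 (tetravalent cerium) in MeCN/H2O at 0 °C oxidises F6 to the 2,5-dimethoxyquinone F7. Hydrolysis of the methoxy group next to the side chain (aq. KOH, MeOH, then acid) gives 26; the regiochemistry of this last exchange would have to be confirmed.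

## Further compounds

F1 | step 12 | exocyclic (E)-[(trimethylsilyl)methylidene] decalin, C1 β-OH, C15 OSiPh2t-Bu | C[Si](C)(C)/C=C1\CC[C@@H](O)[C@@]2(C)[C@H]1CC[C@H](C)[C@@]2(C)CO[Si](c3ccccc3)(c3ccccc3)C(C)(C)C
F2 | step 12 | Δ3 decalin with C4 CH2SiMe3, C1 β-OH, C15 OSiPh2t-Bu | C[Si](C)(C)CC1=CC[C@@H](O)[C@@]2(C)[C@H]1CC[C@H](C)[C@@]2(C)CO[Si](c3ccccc3)(c3ccccc3)C(C)(C)C
F3 | step 9 | (4Z,8S,9S)-ten-membered ketone (C10=O, C1 CH2) | O=C1CCC/C(C[Si](C)(C)C)=C/CC[C@H](C)[C@@]1(C)CO[Si](c2ccccc2)(c2ccccc2)C(C)(C)C
F4 | step 18 | C15 (2,3,5,6-tetramethoxyphenyl)carbinol of the decalin (C15 epimer mixture) | C=C1CCC[C@@]2(C)[C@H]1CC[C@H](C)[C@@]2(C)C(O)c1c(OC)c(OC)cc(OC)c1OC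
F5 | step 18 | S-methyl xanthate of F4 | C=C1CCC[C@@]2(C)[C@H]1CC[C@H](C)[C@@]2(C)C(OC(=S)SC)c1c(OC)c(OC)cc(OC)c1OC
F6 | step 18 | C15 (2,3,5,6-tetramethoxyphenyl) decalin | C=C1CCC[C@@]2(C)[C@H]1CC[C@H](C)[C@@]2(C)Cc1c(OC)c(OC)cc(OC)c1OC
F7 | step 18 | 3-(decalinylmethyl)-2,5-dimethoxy-1,4-benzoquinone | C=C1CCC[C@@]2(C)[C@H]1CC[C@H](C)[C@@]2(C)CC1=C(OC)C(=O)C=C(OC)C1=O
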